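**Retrosynthetic overview**

1. Target 33 ⇐ acetylation of carbinol 32 ⇐ SmI2 Barbier union (C11–C1′ bond) of lactone iodide 25 (rings B and C) with ring A ketone 30.
2. Lactone C10=O ⇐ ether CH2 (RuO4) ⇐ angular methyl. The strategy rests on C10 standing axial on quaternary C4 and 1,3-diaxial (across C5) to the axial C9 oxygen on the ring C chair, so that a C9 alkoxy radical takes a C10 hydrogen and the oxygen then closes the O–C10 oxolane (22 ⇐ 19).
3. 19 ⇐ hydroxyl-directed hydrogenation of C1=C5 ⇐ methyl addition to enone 17 ⇐ Appel inversion at C6 ⇐ ring B by gold-catalysed 5-exo-dig closure C5–C1 of a silyl enol ether onto a butynyl chain, then epoxidation/E1cB opening for the C11 oxygen.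
4. C4 and C6 ⇐ two anti cuprate additions (chain, then methyl) to (S)-4-silyloxycyclohexenone 4; the same enone 4 also gives ring A ketone 30.
5. Ring order: ring C (present in 1), ring B (step 8), oxolane (step 15, lactone in step 16), ring A joined last (step 24).

Key step: step 15

Remark (numbering, used for all intermediates): ring B = C1 (bears C11H2), C2, C3, C4, C5; ring C = C4, C5, C9, C8, C7, C6; C10 = the carbon on C4 (methyl, later lactone C=O); ring A atoms are primed (C1′ carbinol, C3′ CMe2, C4′ CHBr).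
Remark (assumption): RuCl[(S,S)-TsDPEN](p-cymene) is taken to reduce 1 with the sense known for aryl ketones (alkene in the place of aryl), giving (8S)-2; the mirror-image catalyst would be used otherwise. Metal alkoxides and enolates that are only protonated on work-up are not numbered.

**Route**

Step 1
Reactants: 1 1,4-dioxaspiro[4.5]dec-6-en-8-one
Product: 2 (8S)-1,4-dioxaspiro[4.5]dec-6-en-8-ol
Conditions: RuCl[(S,S)-TsDPEN](p-cymene) (1 mol%), HCO2Na, n-Bu4NCl (cat.), H2O/CH2Cl2, rt
Reagents that add atoms: none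
Why: Noyori asymmetric transfer hydrogenation reduces the enone carbonyl 1,2 and should set the future C6 carbinol as (S), the alkene taking the place an aryl group has in aryl ketone reductions.

Step 2
Reactants: 2 (8S)-1,4-dioxaspiro[4.5]dec-6-en-8-ol
Product: 3 (8S)-8-(tert-butyldimethylsilyloxy)-1,4-dioxaspiro[4.5]dec-6-ene
Conditions: TBSCl, imidazole, DMF, rt
Reagents that add atoms: tert-butyldimethylsilyl chloride, CC(C)(C)[Si](C)(C)Cl
Why: Imidazole-promoted silylation of a secondary allylic alcohol, without change at the stereocenter.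

Step 3
Reactants: 3 (8S)-8-(tert-butyldimethylsilyloxy)-1,4-dioxaspiro[4.5]dec-6-ene
Product: 4 (4S)-4-(tert-butyldimethylsilyloxy)cyclohex-2-en-1-one
Conditions: PPTS, acetone/H2O (10:1), 45 °C
Reagents that add atoms: water, O
Why: Acid-catalysed hydrolysis of the allylic ketal; the secondary silyl ether should survive PPTS and the γ-stereocenter is not touched.

Step 4
Reactants: 4 (4S)-4-(tert-butyldimethylsilyloxy)cyclohex-2-en-1-one; 5 (4-bromobut-1-yn-1-yl)trimethylsilane
Product: 7 (3S,4S)-4-(tert-butyldimethylsilyloxy)-1-(trimethylsilyloxy)-3-[4-(trimethylsilyl)but-3-yn-1-yl]cyclohex-1-ene, via Grignard reagent 6 (not isolated)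
Conditions: 5, Mg, THF, 45 °C; then CuBr·SMe2 (10 mol%), TMSCl, 4, THF, −78 °C
Reagents that add atoms: chlorotrimethylsilane, C[Si](C)(C)Cl
Why: Copper-catalysed conjugate addition of a Grignard reagent with TMSCl trapping; the chain enters anti to the silyloxy group, and this transient stereocenter is removed in step 5.

Step 5
Reactants: 7 (3S,4S)-4-(tert-butyldimethylsilyloxy)-1-(trimethylsilyloxy)-3-[4-(trimethylsilyl)but-3-yn-1-yl]cyclohex-1-ene
Product: 8 (4S)-4-(tert-butyldimethylsilyloxy)-3-[4-(trimethylsilyl)but-3-yn-1-yl]cyclohex-2-en-1-one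
Conditions: Pd(OAc)2 (1.05 equiv), MeCN, rt
Reagents that add atoms: none
Why: Saegusa–Ito oxidation; the palladium enolate loses the hydrogen on the chain-bearing carbon (future C4) by β-hydride elimination and restores the enone, now β-substituted.

Step 6
Reactants: 8 (4S)-4-(tert-butyldimethylsilyloxy)-3-[4-(trimethylsilyl)but-3-yn-1-yl]cyclohex-2-en-1-one
Product: 10 (3R,4S)-4-(tert-butyldimethylsilyloxy)-3-methyl-1-(triisopropylsilyloxy)-3-[4-(trimethylsilyl)but-3-yn-1-yl]cyclohex-1-ene, via lithium enolate 9 (not isolated)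
Conditions: Me2CuLi (from MeLi and CuI), Et2O, −78 → −20 °C; then TIPSOTf, Et3N, −78 → 0 °C
Reagents that add atoms: methyllithium (delivered as Me2CuLi), [Li]C; triisopropylsilyl trifluoromethanesulfonate, CC(C)[Si](C(C)C)(C(C)C)OS(=O)(=O)C(F)(F)F
Why: Gilman cuprate conjugate addition anti to the C6 silyloxy group creates quaternary C4 with the methyl (C10) trans to oxygen, and O-silylation of the enolate fixes the enol ether toward C5.

Step 7
Reactants: 10 (3R,4S)-4-(tert-butyldimethylsilyloxy)-3-methyl-1-(triisopropylsilyloxy)-3-[4-(trimethylsilyl)but-3-yn-1-yl]cyclohex-1-ene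
Product: 11 (3R,4S)-3-(but-3-yn-1-yl)-4-(tert-butyldimethylsilyloxy)-3-methyl-1-(triisopropylsilyloxy)cyclohex-1-ene
Conditions: K2CO3, MeOH, rt
Reagents that add atoms: none
Why: Base-mediated protodesilylation of the alkynylsilane; the triisopropylsilyl enol ether and the secondary silyl ether should be stable to K2CO3 in methanol.

Step 8
Reactants: 11 (3R,4S)-3-(but-3-yn-1-yl)-4-(tert-butyldimethylsilyloxy)-3-methyl-1-(triisopropylsilyloxy)cyclohex-1-ene
Product: 12 (3aS,7S,7aR)-7-(tert-butyldimethylsilyloxy)-7a-methyl-3-methylideneoctahydro-4H-inden-4-one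
Conditions: Ph3PAuCl (5 mol%), AgBF4 (5 mol%), CH2Cl2/MeOH (10:1), rt → 40 °C
Reagents that add atoms: none
Why: Gold-catalysed Conia-ene-type carbocyclization of a silyl enol ether (Toste); C5 attacks the alkyne activated by Ph3PAu+ in a 5-exo-dig mode, methanol takes the silyl group, and the two-carbon tether on C4 forces the cis ring fusion.

Step 9
Reactants: 12 (3aS,7S,7aR)-7-(tert-butyldimethylsilyloxy)-7a-methyl-3-methylideneoctahydro-4H-inden-4-one
Product: 13 spiro-epoxide of 12 at C1=C11 (both epimers at C1)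
Conditions: mCPBA, NaHCO3, CH2Cl2, 0 °C
Reagents that add atoms: 3-chloroperoxybenzoic acid, OOC(=O)c1cccc(Cl)c1
Why: Prilezhaev epoxidation of the 1,1-disubstituted alkene, which should be faster than Baeyer–Villiger oxidation of the ketone at 0 °C; the configuration at C1 is erased in step 10.

Step 10
Reactants: 13 spiro-epoxide of 12
Product: 15 [(7S,7aR)-7-(tert-butyldimethylsilyloxy)-7a-methyl-4-oxo-2,4,5,6,7,7a-hexahydro-1H-inden-3-yl]methyl 2,2-dimethylpropanoate, via hydroxymethyl enone 14 (not isolated)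
Conditions: DBU, CH2Cl2, 0 °C → rt; then PivCl, DMAP (cat.), 0 °C
Reagents that add atoms: pivaloyl chloride, CC(C)(C)C(=O)Cl
Why: DBU removes the C5 proton and opens the β,γ-epoxide (E1cB) to the γ-hydroxy enone with the C1=C5 double bond; DMAP-catalysed acylation in the same flask caps the C11 hydroxyl before it can close onto the ketone and aromatize to a furan.

Step 11
Reactants: 15 the pivalate enone with C6 silyl ether
Product: 16 [(7S,7aR)-7-hydroxy-7a-methyl-4-oxo-2,4,5,6,7,7a-hexahydro-1H-inden-3-yl]methyl 2,2-dimethylpropanoate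
Conditions: HF (48% aq.), MeCN, 0 °C → rt
Reagents that add atoms: none
Why: Fluoride-mediated cleavage of the hindered secondary silyl ether; enone and pivalate are stable to aqueous HF in acetonitrile.

Step 12
Reactants: 16 the C6 alcohol (hydroxyl trans to C10, pseudo-axial)
Product: 17 [(7R,7aR)-7-bromo-7a-methyl-4-oxo-2,4,5,6,7,7a-hexahydro-1H-inden-3-yl]methyl 2,2-dimethylpropanoate
Conditions: CBr4, PPh3, toluene, 60 °C
Reagents that add atoms: carbon tetrabromide, BrC(Br)(Br)Br
Why: Appel reaction; bromide displaces the alkoxyphosphonium group with inversion (SN2), the known way to turn an axial neopentyl carbinol next to a fully substituted carbon into the equatorial bromide in brominated terpenoid rings, so the C6 bromine ends cis to C10.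

Step 13
Reactants: 17 the bromo enone pivalate
Product: 18 [(4S,7R,7aR)-7-bromo-4-hydroxy-4,7a-dimethyl-2,4,5,6,7,7a-hexahydro-1H-inden-3-yl]methyl 2,2-dimethylpropanoate
Conditions: MeMgBr, CeCl3 (anhydrous), THF, −78 °C
Reagents that add atoms: methylmagnesium bromide, C[Mg]Br
Why: Imamoto organocerium 1,2-addition; MeCeCl2 is non-basic and should spare the pivalate and the bromide, and it should attack C9 from the face opposite the pseudo-axial C4 methyl, placing the C9 hydroxyl cis to C10.

Step 14
Reactants: 18 the tertiary allylic alcohol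
Product: 19 [(3S,3aS,4S,7R,7aR)-7-bromo-4-hydroxy-4,7a-dimethyloctahydro-1H-inden-3-yl]methyl 2,2-dimethylpropanoate
Conditions: H2 (50 bar), [Ir(cod)(PCy3)(py)]PF6 (10 mol%), CH2Cl2, rt
Reagents that add atoms: none
Why: Hydroxyl-directed hydrogenation (Crabtree–Stork); the cationic iridium complex binds the C9 hydroxyl and delivers both hydrogens to the C1=C5 face syn to it, which sets H5 and H1 cis to C10 (cis-hydrindane, C11 cis to C9).

Step 15
Reactants: 19 the bromo hydrindanol pivalate
Product: 22 bridged ether pivalate (C9–O–C10H2 oxolane on the bromo hydrindane), via hypoiodite 20 (not isolated), via iodomethyl carbinol 21 (not isolated)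
Conditions: PhI(OAc)2 (1.5 equiv), I2 (1 equiv), cyclohexane, hν (tungsten lamp), 40 °C
Reagents that add atoms: none
Why: AcOI formed from PhI(OAc)2 and I2 converts the C9 hydroxyl into hypoiodite 20, visible light cleaves the O–I bond, the C9 alkoxy radical takes a hydrogen from the C10 methyl through a chair-like six-membered transition state (1,5-hydrogen transfer), the C10 radical is capped by iodine to give 21, and the C9 oxygen displaces the iodide. The closest known reaction type is the Suárez hypoiodite reaction of steroidal alcohols that carry a 1,3-diaxial angular methyl group (6β-ol to 6β,19-ether, 11β-ol to 11β,18-ether). The oxolane closes in a 5-exo-tet mode and completes a 6-oxabicyclo[3.2.1]octane; no stereocenter is created, since C4 and C9 are already set and C10 is a CH2 group. The step needs site selectivity among the C–H bonds three bonds from C9 (C10, C3, C6, C2, C11) and hydrogen transfer must outrun β-scission of C9–C5. This should be secured by the ring C chair in which the C4 methyl and the C9 oxygen are axial on the same face and within reach of each other, while C1 with C2 and C11 is antiperiplanar to the oxygen and H6 lies on the other face; that chair should be favoured because the other one places C3 and the C9 methyl 1,3-diaxial and the bromine axial. The equatorial C6 bromide and the pivalate are not expected to react under these neutral radical conditions.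

Step 16
Reactants: 22 the bridged ether pivalate
Product: 23 bridged lactone pivalate (C10=O)
Conditions: RuCl3·xH2O (5 mol%), NaIO4, CCl4/MeCN/H2O, rt
Reagents that add atoms: sodium periodate, [Na+].[O-]I(=O)(=O)=O
Why: RuO4 (made from RuCl3 and NaIO4) oxidation of an ether α-CH2 to the lactone; C10 is the only ether carbon that bears hydrogen, and ester and bromide are inert.

Step 17
Reactants: 23 the lactone pivalate
Product: 24 lactone primary alcohol (C11–OH)
Conditions: NaOMe, MeOH, 40 °C; AcOH quench
Reagents that add atoms: none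
Why: Base-catalysed transesterification (Zemplén type); the lactone carbonyl sits on quaternary C4 with a tertiary alkoxy group and is far more hindered than the primary pivalate, and any opened hydroxy ester should relactonize on the acidic quench.

Step 18
Reactants: 24 the lactone alcohol
Product: 25 lactone primary iodide (C11–I)
Conditions: I2, PPh3, imidazole, CH2Cl2, 0 °C → rt
Reagents that add atoms: iodine, II
Why: Garegg–Samuelsson (Appel-type) iodination of the primary alcohol by SN2; the neopentyl secondary bromide and the lactone do not react.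

Step 19
Reactants: 4 (4S)-4-(tert-butyldimethylsilyloxy)cyclohex-2-en-1-one
Product: 26 (3S,4S)-4-(tert-butyldimethylsilyloxy)-3-methyl-1-(trimethylsilyloxy)cyclohex-1-ene
Conditions: MeMgBr, CuBr·SMe2 (10 mol%), TMSCl, THF, −78 °C
Reagents that add atoms: methylmagnesium bromide, C[Mg]Br; chlorotrimethylsilane, C[Si](C)(C)Cl
Why: Copper-catalysed conjugate addition with TMSCl trapping, anti to the silyloxy group; the new stereocenter is removed in step 20.

Step 20
Reactants: 26 (3S,4S)-4-(tert-butyldimethylsilyloxy)-3-methyl-1-(trimethylsilyloxy)cyclohex-1-ene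
Product: 27 (4S)-4-(tert-butyldimethylsilyloxy)-3-methylcyclohex-2-en-1-one
Conditions: Pd(OAc)2 (1.05 equiv), MeCN, rt
Reagents that add atoms: none
Why: Saegusa–Ito oxidation of the silyl enol ether to the β-methyl enone.

Step 21
Reactants: 27 (4S)-4-(tert-butyldimethylsilyloxy)-3-methylcyclohex-2-en-1-one
Product: 28 (4S)-4-(tert-butyldimethylsilyloxy)-3,3-dimethylcyclohexan-1-one
Conditions: Me2CuLi (from MeLi and CuI), Et2O, −78 → 0 °C; aq. NH4Cl
Reagents that add atoms: methyllithium (delivered as Me2CuLi), [Li]C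
Why: Gilman cuprate conjugate addition to the β-methyl enone builds the gem-dimethyl carbon C3′; the carbinol stereocenter is untouched.

Step 22
Reactants: 28 (4S)-4-(tert-butyldimethylsilyloxy)-3,3-dimethylcyclohexan-1-one
Product: 29 (4S)-4-hydroxy-3,3-dimethylcyclohexan-1-one
Conditions: HF (48% aq.), MeCN, rt
Reagents that add atoms: none
Why: Fluoride-mediated desilylation; a γ-hydroxy ketone has no elimination pathway.

Step 23
Reactants: 29 (4S)-4-hydroxy-3,3-dimethylcyclohexan-1-one
Product: 30 (4R)-4-bromo-3,3-dimethylcyclohexan-1-one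
Conditions: CBr4, PPh3, CH2Cl2, 40 °C
Reagents that add atoms: carbon tetrabromide, BrC(Br)(Br)Br
Why: Appel reaction with SN2 inversion at the neopentyl carbinol, which the ring can present axially, giving the (R)-bromide; the ketone is not expected to be olefinated without zinc.

Step 24
Reactants: 25 lactone primary iodide; 30 (4R)-4-bromo-3,3-dimethylcyclohexan-1-one
Product: 32 tertiary carbinol (33 without the acetyl group), via alkylsamarium 31 (not isolated)
Conditions: SmI2 (2.5 equiv), NiI2 (2 mol%), THF, 0 °C → rt, slow addition of 25 and 30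
Reagents that add atoms: none
Why: Samarium Barbier reaction (Kagan–Molander); SmI2 should reduce the primary iodide in preference to the secondary bromides and the lactone, and the organosamarium should add to the ketone from the equatorial side, away from the axial C3′ methyl, on the chair with equatorial bromine, giving the axial C1′ hydroxyl cis to the C4′ bromine.

Step 25
Reactants: 32 tertiary carbinol
Product: 33 CNP0133010.1 (target)
Conditions: Ac2O, DMAP, Et3N, CH2Cl2, 40 °C
Reagents that add atoms: acetic anhydride, CC(=O)OC(C)=O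
Why: DMAP-catalysed (Steglich-type) acetylation of the tertiary alcohol; lactone and bromides are inert.

**Compound list**

1 | 1,4-dioxaspiro[4.5]dec-6-en-8-one | O=C1C=CC2(CC1)OCCO2 | starting material
2 | (8S)-1,4-dioxaspiro[4.5]dec-6-en-8-ol | O[C@@H]1C=CC2(CC1)OCCO2 | intermediate
3 | (8S)-8-(tert-butyldimethylsilyloxy)-1,4-dioxaspiro[4.5]dec-6-ene | CC(C)(C)[Si](C)(C)O[C@@H]1C=CC2(CC1)OCCO2 | intermediate
4 | (4S)-4-(tert-butyldimethylsilyloxy)cyclohex-2-en-1-one | O=C1C=C[C@@H](O[Si](C)(C)C(C)(C)C)CC1 | intermediate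
5 | (4-bromobut-1-yn-1-yl)trimethylsilane | C[Si](C)(C)C#CCCBr | starting material
6 | [4-(trimethylsilyl)but-3-yn-1-yl]magnesium bromide | C[Si](C)(C)C#CCC[Mg]Br | intermediate (not isolated)
7 | (3S,4S)-4-(tert-butyldimethylsilyloxy)-1-(trimethylsilyloxy)-3-[4-(trimethylsilyl)but-3-yn-1-yl]cyclohex-1-ene (3,4-trans) | C[Si](C)(C)OC1=C[C@H](CCC#C[Si](C)(C)C)[C@@H](O[Si](C)(C)C(C)(C)C)CC1 | intermediate
8 | (4S)-4-(tert-butyldimethylsilyloxy)-3-[4-(trimethylsilyl)but-3-yn-1-yl]cyclohex-2-en-1-one | O=C1C=C(CCC#C[Si](C)(C)C)[C@@H](O[Si](C)(C)C(C)(C)C)CC1 | intermediate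
9 | lithium enolate (C1=C2) of (3R,4S)-4-(tert-butyldimethylsilyloxy)-3-methyl-3-[4-(trimethylsilyl)but-3-yn-1-yl]cyclohexan-1-one | [Li]OC1=C[C@@](C)(CCC#C[Si](C)(C)C)[C@@H](O[Si](C)(C)C(C)(C)C)CC1 | intermediate (not isolated)
10 | (3R,4S)-4-(tert-butyldimethylsilyloxy)-3-methyl-1-(triisopropylsilyloxy)-3-[4-(trimethylsilyl)but-3-yn-1-yl]cyclohex-1-ene (methyl trans to the silyloxy group) | CC(C)[Si](C(C)C)(C(C)C)OC1=C[C@@](C)(CCC#C[Si](C)(C)C)[C@@H](O[Si](C)(C)C(C)(C)C)CC1 | intermediate
11 | (3R,4S)-3-(but-3-yn-1-yl)-4-(tert-butyldimethylsilyloxy)-3-methyl-1-(triisopropylsilyloxy)cyclohex-1-ene | CC(C)[Si](C(C)C)(C(C)C)OC1=C[C@@](C)(CCC#C)[C@@H](O[Si](C)(C)C(C)(C)C)CC1 | intermediate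
12 | (3aS,7S,7aR)-7-(tert-butyldimethylsilyloxy)-7a-methyl-3-methylideneoctahydro-4H-inden-4-one (cis-fused, silyloxy trans to the angular methyl) | C=C1CC[C@@]2(C)[C@@H](O[Si](C)(C)C(C)(C)C)CCC(=O)[C@@H]12 | intermediate
13 | spiro-epoxide of 12 at C1=C11 (both epimers at C1) | C1OC12CC[C@@]3(C)[C@@H](O[Si](C)(C)C(C)(C)C)CCC(=O)[C@@H]23 | intermediate
14 | (7S,7aR)-7-(tert-butyldimethylsilyloxy)-3-(hydroxymethyl)-7a-methyl-1,2,5,6,7,7a-hexahydro-4H-inden-4-one | OCC1=C2C(=O)CC[C@H](O[Si](C)(C)C(C)(C)C)[C@]2(C)CC1 | intermediate (not isolated)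
15 | [(7S,7aR)-7-(tert-butyldimethylsilyloxy)-7a-methyl-4-oxo-2,4,5,6,7,7a-hexahydro-1H-inden-3-yl]methyl 2,2-dimethylpropanoate | CC(C)(C)C(=O)OCC1=C2C(=O)CC[C@H](O[Si](C)(C)C(C)(C)C)[C@]2(C)CC1 | intermediate
16 | [(7S,7aR)-7-hydroxy-7a-methyl-4-oxo-2,4,5,6,7,7a-hexahydro-1H-inden-3-yl]methyl 2,2-dimethylpropanoate | CC(C)(C)C(=O)OCC1=C2C(=O)CC[C@H](O)[C@]2(C)CC1 | intermediate
17 | [(7R,7aR)-7-bromo-7a-methyl-4-oxo-2,4,5,6,7,7a-hexahydro-1H-inden-3-yl]methyl 2,2-dimethylpropanoate (Br cis to the angular methyl) | CC(C)(C)C(=O)OCC1=C2C(=O)CC[C@@H](Br)[C@]2(C)CC1 | intermediate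
18 | [(4S,7R,7aR)-7-bromo-4-hydroxy-4,7a-dimethyl-2,4,5,6,7,7a-hexahydro-1H-inden-3-yl]methyl 2,2-dimethylpropanoate (OH cis to the angular methyl) | CC(C)(C)C(=O)OCC1=C2[C@@](C)(O)CC[C@@H](Br)[C@]2(C)CC1 | intermediate
19 | [(3S,3aS,4S,7R,7aR)-7-bromo-4-hydroxy-4,7a-dimethyloctahydro-1H-inden-3-yl]methyl 2,2-dimethylpropanoate (key-step precursor) | CC(C)(C)C(=O)OC[C@H]1CC[C@@]2(C)[C@H](Br)CC[C@](C)(O)[C@@H]12 | intermediate
20 | hypoiodite of 19 (C9–O–I) | CC(C)(C)C(=O)OC[C@H]1CC[C@@]2(C)[C@H](Br)CC[C@](C)(OI)[C@@H]12 | intermediate (not isolated)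
21 | 7a-(iodomethyl) analogue of 19 (C10–I, free C9–OH) | CC(C)(C)C(=O)OC[C@H]1CC[C@@]2(CI)[C@H](Br)CC[C@](C)(O)[C@@H]12 | intermediate (not isolated)
22 | bridged ether pivalate (C9–O–C10H2 oxolane across C4 and C9; key-step product) | CC(C)(C)C(=O)OC[C@H]1CC[C@@]23CO[C@@](C)(CC[C@H]2Br)[C@@H]13 | intermediate
23 | bridged lactone pivalate (C10=O) | CC(C)(C)C(=O)OC[C@H]1CC[C@@]23C(=O)O[C@@](C)(CC[C@H]2Br)[C@@H]13 | intermediate
24 | bridged lactone primary alcohol (C11–OH) | OC[C@H]1CC[C@@]23C(=O)O[C@@](C)(CC[C@H]2Br)[C@@H]13 | intermediate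
25 | bridged lactone primary iodide (C11–I) | IC[C@H]1CC[C@@]23C(=O)O[C@@](C)(CC[C@H]2Br)[C@@H]13 | intermediate
26 | (3S,4S)-4-(tert-butyldimethylsilyloxy)-3-methyl-1-(trimethylsilyloxy)cyclohex-1-ene (3,4-trans) | C[Si](C)(C)OC1=C[C@H](C)[C@@H](O[Si](C)(C)C(C)(C)C)CC1 | intermediate
27 | (4S)-4-(tert-butyldimethylsilyloxy)-3-methylcyclohex-2-en-1-one | O=C1C=C(C)[C@@H](O[Si](C)(C)C(C)(C)C)CC1 | intermediate
28 | (4S)-4-(tert-butyldimethylsilyloxy)-3,3-dimethylcyclohexan-1-one | O=C1CC(C)(C)[C@@H](O[Si](C)(C)C(C)(C)C)CC1 | intermediate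
29 | (4S)-4-hydroxy-3,3-dimethylcyclohexan-1-one | O=C1CC(C)(C)[C@@H](O)CC1 | intermediate
30 | (4R)-4-bromo-3,3-dimethylcyclohexan-1-one | O=C1CC(C)(C)[C@H](Br)CC1 | intermediate
31 | alkylsamarium diiodide from 25 (C11–SmI2) | I[Sm](I)C[C@H]1CC[C@@]23C(=O)O[C@@](C)(CC[C@H]2Br)[C@@H]13 | intermediate (not isolated)
32 | tertiary carbinol, 33 without the acetyl group (C1′–OH cis to C4′–Br) | O[C@@]1(C[C@H]2CC[C@@]34C(=O)O[C@@](C)(CC[C@H]3Br)[C@@H]24)CC[C@@H](Br)C(C)(C)C1 | intermediate
33 | CNP0133010.1 | CC(=O)O[C@@]1(C[C@H]2CC[C@@]34C(=O)O[C@@](C)(CC[C@H]3Br)[C@@H]24)CC[C@@H](Br)C(C)(C)C1 | target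

**Summary**

Total step count: 25. Longest linear sequence: 20 steps (steps 1–18, 24, 25); the ring A branch (steps 19–23) starts from intermediate 4.

**Steps most likely to fail**

Step 15 (key step). The hindered tertiary hypoiodite may form slowly, and the alkoxy radical may then be lost to β-scission of the C9–C5 bond or to hydrogen abstraction from C11 or C2 through the minor ring C chair. Fallback by Barton nitrite photolysis: from 19, NOCl in pyridine gives the nitrite ester F1. Irradiation (350 nm, benzene, 0–10 °C) generates the same C9 alkoxy radical at low temperature, where hydrogen transfer is favoured over fragmentation, and the C10 nitroso compound tautomerizes to the oxime F2. NaNO2 in aqueous AcOH cleaves the oxime to the aldehyde, which closes onto the C9 hydroxyl as the lactol F3. TEMPO (cat.) with PhI(OAc)2 oxidizes the lactol to lactone 23, where the route is rejoined; step 16 is bypassed.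

Step 12. The alkoxyphosphonium group at the neopentyl, pseudo-axial C6 position may ionize with a 1,2-shift of the antiperiplanar C10 methyl (the resulting C4 cation is allylic) or lose H7, instead of undergoing backside attack. Fallback: the displacement is moved behind the saturation of ring B. From 15, MeMgBr/CeCl3 gives the tertiary allylic alcohol F4, hydrogenation with [Ir(cod)(PCy3)(py)]PF6 gives the hydrindanol silyl ether F5, and aqueous HF in MeCN gives the diol F6. CBr4/PPh3 should then convert only the secondary hydroxyl, with inversion, to give 19, where the route is rejoined. On F6 no alkene flanks C4, and ring C can flip so that bromide enters past hydrogen atoms only.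

Step 24. SmI2 may reduce the ketone of 30 or the two secondary C–Br bonds faster than it couples the fragments, and the facial selectivity depends on the bromoketone reacting through the chair with equatorial bromine. Fallback: the union is moved ahead of the ether oxidation, so that a non-reducing organocerium reagent can be used. From 22, NaOMe/MeOH gives the ether alcohol F7 and I2/PPh3/imidazole gives the ether iodide F8. t-BuLi (2 equiv, Et2O/pentane, −78 °C), then CeCl3 and ketone 30 give the tertiary carbinol F9, and Ac2O/DMAP gives the acetate F10. RuCl3/NaIO4 then oxidizes the ether CH2 to the lactone, which is target 33.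

**Further compounds**

F1 | step 15 | nitrite ester of 19 (C9–O–N=O) | CC(C)(C)C(=O)OC[C@H]1CC[C@@]2(C)[C@H](Br)CC[C@](C)(ON=O)[C@@H]12
F2 | step 15 | C10 oxime with free C9 hydroxyl | CC(C)(C)C(=O)OC[C@H]1CC[C@@]2(C=NO)[C@H](Br)CC[C@](C)(O)[C@@H]12
F3 | step 15 | bridged lactol pivalate (C10 hemiacetal, both epimers) | CC(C)(C)C(=O)OC[C@H]1CC[C@@]23C(O)O[C@@](C)(CC[C@H]2Br)[C@@H]13
F4 | step 12 | tertiary allylic alcohol with C6 silyl ether | CC(C)(C)C(=O)OCC1=C2[C@@](C)(O)CC[C@H](O[Si](C)(C)C(C)(C)C)[C@]2(C)CC1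
F5 | step 12 | hydrindanol with C6 silyl ether | CC(C)(C)C(=O)OC[C@H]1CC[C@@]2(C)[C@@H](O[Si](C)(C)C(C)(C)C)CC[C@](C)(O)[C@@H]12
F6 | step 12 | hydrindane C6,C9-diol pivalate (C6 hydroxyl trans to C10) | CC(C)(C)C(=O)OC[C@H]1CC[C@@]2(C)[C@@H](O)CC[C@](C)(O)[C@@H]12
F7 | step 24 | bridged ether primary alcohol | OC[C@H]1CC[C@@]23CO[C@@](C)(CC[C@H]2Br)[C@@H]13
F8 | step 24 | bridged ether primary iodide | IC[C@H]1CC[C@@]23CO[C@@](C)(CC[C@H]2Br)[C@@H]13
F9 | step 24 | tertiary carbinol at the ether oxidation level | O[C@@]1(C[C@H]2CC[C@@]34CO[C@@](C)(CC[C@H]3Br)[C@@H]24)CC[C@@H](Br)C(C)(C)C1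
F10 | step 24 | tertiary acetate at the ether oxidation level | CC(=O)O[C@@]1(C[C@H]2CC[C@@]34CO[C@@](C)(CC[C@H]3Br)[C@@H]24)CC[C@@H](Br)C(C)(C)C1
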